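**Plan**
- Retrosynthesis: open the 3(2H)-furanone at O–C3 (back to a C10-hydroxy ynone), cut C1–C2 (ten-membered ring) and C3–C4 (enyne), and remove the C8 angelate. The seco chain is then cut in one operation at C8–C9, C7–C8 and C11–C13 into a 2-silyl-1,3-dithiane, a 2-methylglycidyl ether, a 5-alkenyl butenolide and MeI. The butenolide is cut at C7=C11 (metathesis) and C6–C7 (vinyl addition).
- Enabling feature: C8 is a carbinol carbon between C9H2–C10(O) (epoxide retron) and C7, the β-carbon of the α-methyl γ-lactone ring (conjugate addition/alkylation retron), so one dithiane carbon can act twice as an acyl anion.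
- Forward order: γ-lactone ring first (RCM), then the chain joined in one flask by the dithiane relay, then the ten-membered carbocycle by Nozaki–Hiyama–Kishi alkynylation, and the furanone ring last by 5-endo-dig cyclisation.
- Stereochemistry: C10 from Sharpless epoxidation; C6 from catalytic asymmetric vinylation; C7 and C11 relayed from C6 in the key step (anti, anti); C8 from CBS reduction; 4Z from trans-hydroalumination/iodination; angelate geometry from angelic acid.

Key step: step 9

Remark: carbons are numbered as in the germacranolide skeleton of the target (C1 ring ketone, C3 and C10 joined through the furanone oxygen, C6 lactone oxygen, C8 ester, C12 lactone carbonyl, C13/C14/C15 the methyls on C11/C10/C4); the ester is read as the (Z)-2-methylbut-2-enoate (angelate) and the target as (4Z,6R,7R,8R,10R,11S).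

**Step 1**
Reactants: 1 1,3-dithiane
Product: 3 2-(tert-butyldimethylsilyl)-1,3-dithiane, via 2-lithio-1,3-dithiane 2 (not isolated)
Conditions: n-BuLi, THF, −30 °C; then TBSCl, −78 °C → rt
Reagents that add atoms: tert-butyldimethylsilyl chloride, CC(C)(C)[Si](C)(C)Cl
Why: Deprotonation of the dithioacetal C–H and C-silylation of the 2-lithio-dithiane (Corey–Seebach umpolung chemistry) is the standard entry to 2-silyl dithianes.

**Step 2**
Reactants: 4 2-methylprop-2-en-1-ol
Product: 5 (S)-2-methylglycidol
Conditions: Ti(OiPr)4 (5 mol %), L-(+)-diisopropyl tartrate (6 mol %), cumene hydroperoxide, 4 Å MS, CH2Cl2, −20 °C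
Reagents that add atoms: cumene hydroperoxide, CC(C)(OO)c1ccccc1
Why: Sharpless asymmetric epoxidation of a 2-substituted allylic alcohol, in which the L-(+)-tartrate should give the 2S epoxy alcohol, the configuration that becomes C10.

**Step 3**
Reactants: 5 (S)-2-methylglycidol
Product: 6 (2R)-2-{[(4-methoxybenzyl)oxy]methyl}-2-methyloxirane
Conditions: NaH, PMBCl, Bu4NI (cat.), THF/DMF, 0 °C → rt
Reagents that add atoms: 4-methoxybenzyl chloride, COc1ccc(CCl)cc1
Why: Williamson etherification of the primary alkoxide leaves the stereocentre untouched (the descriptor changes only by CIP priority), and any Payne equilibration of this symmetrical glycidol regenerates the same enantiomer.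

**Step 4**
Reactants: 7 but-2-yn-1-ol
Product: 9 (2Z)-3-iodobut-2-en-1-ol, via cyclic alkenylalanate 8 (not isolated)
Conditions: Red-Al, THF, 0 °C → rt; then I2, −78 → 0 °C
Reagents that add atoms: iodine, II
Why: trans-Hydroalumination of the propargylic alkoxide places aluminium on C3 in a five-membered alanate and iodinolysis with retention gives the (Z)-3-iodoallylic alcohol, which fixes the C4=C5 geometry.

**Step 5**
Reactants: 9 (2Z)-3-iodobut-2-en-1-ol
Product: 10 (2Z)-3-iodobut-2-enal
Conditions: activated MnO2, CH2Cl2, rt, dark (carried on crude)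
Reagents that add atoms: none
Why: Neutral allylic oxidation with MnO2 should give the β-iodo enal without Z/E isomerisation.

**Step 6**
Reactants: 10 (2Z)-3-iodobut-2-enal
Product: 11 (3S,4Z)-5-iodohexa-1,4-dien-3-ol
Conditions: divinylzinc (salt-free stock solution from ZnCl2 and vinylmagnesium bromide), (−)-DAIB (10 mol %), toluene, −30 → 0 °C
Reagents that add atoms: divinylzinc, C=C[Zn]C=C
Why: Amino-alcohol-catalysed asymmetric addition of an alkenylzinc to an α,β-unsaturated aldehyde, in which (−)-DAIB directs the transferred group to the Si face as with other enals and should give the 3S carbinol that becomes C6.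

**Step 7**
Reactants: 11 (3S,4Z)-5-iodohexa-1,4-dien-3-ol
Product: 12 (3S,4Z)-5-iodohexa-1,4-dien-3-yl prop-2-enoate
Conditions: acryloyl chloride, iPr2NEt, CH2Cl2, −78 → 0 °C
Reagents that add atoms: acryloyl chloride, C=CC(=O)Cl
Why: Simple O-acylation at low temperature, cold enough to avoid allylic transposition of the bis-allylic ester.

**Step 8**
Reactants: 12 (3S,4Z)-5-iodohexa-1,4-dien-3-yl prop-2-enoate
Product: 13 (5S)-5-[(1Z)-2-iodoprop-1-en-1-yl]furan-2(5H)-one
Conditions: Grubbs second-generation catalyst (5 mol %), CH2Cl2 (0.005 M), 40 °C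
Reagents that add atoms: none
Why: Ring-closing metathesis of the acrylate with the terminal vinyl group closes the butenolide with loss of ethene, the trisubstituted iodoalkene being too hindered and electron-poor to engage the ruthenium carbene.

**Step 9**
Reactants: 3 2-(tert-butyldimethylsilyl)-1,3-dithiane; 6 (2R)-PMB 2-methylglycidyl ether; 13 (5S)-5-[(1Z)-2-iodoprop-1-en-1-yl]furan-2(5H)-one
Product: 18 (3S,4S,5S)-4-{2-[(2R)-2-(tert-butyldimethylsilyloxy)-3-(4-methoxybenzyloxy)-2-methylpropyl]-1,3-dithian-2-yl}-5-[(1Z)-2-iodoprop-1-en-1-yl]-3-methyloxolan-2-one (C8-dithiane seco-lactone), via lithiated silyl dithiane 14 (not isolated), via C-silyl lithium alkoxide 15 (not isolated), via O-silyl lithiodithiane 16 (not isolated), via lithium lactone enolate 17 (not isolated)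
Conditions: 3, t-BuLi, Et2O, −78 → −45 °C; 6 in Et2O, −78 → −25 °C; then 13 in THF/HMPA, −78 °C; then MeI, −78 → −40 °C; NH4Cl
Reagents that add atoms: iodomethane, CI
Why: The 2-lithio-2-silyl-dithiane opens the epoxide at its unsubstituted carbon (C8–C9) to a tertiary lithium alkoxide that is stable in ether, and HMPA then triggers a 1,4-Brook rearrangement that silylates the C10 oxygen and regenerates a dithiane anion at C8. This anion adds 1,4 to the butenolide (C7–C8) and the resulting lactone enolate is C-methylated by iodomethane (C11–C13). The closest known reaction types are the solvent-controlled anion-relay (silyl-dithiane linchpin) coupling with epoxides and the tandem conjugate addition–enolate alkylation of 5-substituted butenolides with lithiated dithianes; no ring is closed. C7 is set by attack anti to the C6 alkenyl group and C11 by methylation anti to the new, bulky C7 substituent, which gives the trans,trans lactone, while C10 is carried unchanged from the epoxide. The step needs 1,4- over 1,2-addition and addition over γ-deprotonation, which the soft HMPA-solvated dithiane anion, the lactone (not ketone) carbonyl and the low temperature should secure, and the order of addition ensures that each electrophile meets only the anion meant for it.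

**Step 10**
Reactants: 18 C8-dithiane seco-lactone
Product: 19 (3S,4S,5S)-4-[(3R)-3-(tert-butyldimethylsilyloxy)-4-(4-methoxybenzyloxy)-3-methylbutanoyl]-5-[(1Z)-2-iodoprop-1-en-1-yl]-3-methyloxolan-2-one (C8 ketone)
Conditions: MeI, CaCO3, MeCN/H2O (9:1), 45 °C
Reagents that add atoms: water, O
Why: Alkylative dithiane hydrolysis (S-methylation, thionium formation, attack of water) runs near neutrality, which spares the PMB and silyl ethers and should avoid both C7 epimerisation and β-elimination of the C6 carboxylate from the new ketone.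

**Step 11**
Reactants: 19 C8 ketone
Product: 20 (8R)-alcohol [target numbering 6S,7R,8R,10R,11S; C1–OPMB, C10–OTBS, (Z)-C4 iodide]
Conditions: (S)-2-methyl-CBS-oxazaborolidine (0.5 equiv), BH3·SMe2, THF, −30 °C; MeOH quench
Reagents that add atoms: none
Why: Corey–Bakshi–Shibata reduction in which the (S)-catalyst treats the α-branched C7 side as the large group and should deliver the 8R carbinol (the sense also predicted by a Felkin–Anh approach anti to the C6 arm), under neutral borane conditions that leave no free alkoxide to translactonise.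

**Step 12**
Reactants: 20 (8R)-alcohol
Product: 21 C8 angelate [6S,7R,8R,10R,11S; C1–OPMB, C10–OTBS, (Z)-C4 iodide]
Conditions: angelic acid, 2,4,6-trichlorobenzoyl chloride, Et3N, toluene, rt; then 20, 75 °C
Reagents that add atoms: angelic acid [(Z)-2-methylbut-2-enoic acid], C/C=C(/C)C(=O)O
Why: Yamaguchi-type esterification through the angelic 2,4,6-trichlorobenzoic mixed anhydride without nucleophilic catalyst is the established way to transfer an angeloyl group to a hindered secondary alcohol without Z→E isomerisation to the tiglate.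

**Step 13**
Reactants: 21 C8 angelate
Product: 22 (Z)-enyne silane [6R,7R,8R,10R,11S; C3–C4 bond formed, C2–SiMe3]
Conditions: ethynyltrimethylsilane, Pd(PPh3)2Cl2 (5 mol %), CuI (10 mol %), Et3N, THF, rt
Reagents that add atoms: ethynyltrimethylsilane, C#C[Si](C)(C)C
Why: Sonogashira coupling of an alkenyl iodide proceeds with retention of the Z geometry and installs C2–C3 on C4.

**Step 14**
Reactants: 22 (Z)-enyne silane
Product: 23 C1 primary alcohol
Conditions: DDQ, CH2Cl2/pH 7 buffer (10:1), 0 °C
Reagents that add atoms: none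
Why: Oxidative PMB cleavage by DDQ (hydride abstraction, hydrolysis of the oxocarbenium ion) is selective for the electron-rich benzyl ether over the silyl ether, the enoate and the enyne.

**Step 15**
Reactants: 23 C1 primary alcohol
Product: 24 1-iodoalkyne alcohol
Conditions: N-iodosuccinimide, AgNO3 (10 mol %), DMF, rt, dark
Reagents that add atoms: N-iodosuccinimide, O=C1CCC(=O)N1I
Why: Silver-catalysed iododesilylation converts the alkynylsilane directly into the 1-iodoalkyne needed for chromium insertion.

**Step 16**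
Reactants: 24 1-iodoalkyne alcohol
Product: 25 C1 aldehyde (iodoalkyne aldehyde)
Conditions: Dess–Martin periodinane, CH2Cl2, 0 °C → rt
Reagents that add atoms: none
Why: Dess–Martin oxidation of the neopentyl primary alcohol gives a non-enolisable α-silyloxy aldehyde and tolerates the iodoalkyne and both esters.

**Step 17**
Reactants: 25 C1 aldehyde
Product: 26 ten-membered cyclic propargylic alcohol (C1 epimers; 6R,7R,8R,10R,11S)
Conditions: CrCl2 (8 equiv), NiCl2 (2 mol %), degassed THF, rt, syringe-pump addition (final 0.002 M)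
Reagents that add atoms: none
Why: Intramolecular Nozaki–Hiyama–Kishi alkynylation, in which the alkynylchromium(III) species adds chemoselectively to the aldehyde, is a proven closure for ten-membered enyne rings, and the C1 configuration is irrelevant because it is oxidised later.

**Step 18**
Reactants: 26 cyclic propargylic alcohol
Product: 27 cyclic C1,C10-diol
Conditions: HF·pyridine, pyridine, THF, 0 °C → rt
Reagents that add atoms: none
Why: Fluoride cleavage of the tertiary silyl ether under buffered acidic conditions should leave the angelate, the lactone and the enyne intact, and is done before the sensitive ynone exists.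

**Step 19**
Reactants: 27 cyclic C1,C10-diol
Product: 29 target compound CNP0278264.1, via hydroxy ynone 28 (not isolated)
Conditions: IBX, DMSO, rt; aqueous work-up; then Ph3PAuNTf2 (5 mol %), toluene, rt
Reagents that add atoms: none
Why: IBX oxidises the secondary propargylic alcohol of the 1,2-diol without glycol cleavage, and gold(I) activation of the ynone then induces 5-endo-dig addition of the C10 hydroxyl to C3 (cycloisomerisation of a γ-hydroxy ynone to a 3(2H)-furanone), which creates no new stereocentre.

**Compound list**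
1 | 1,3-dithiane | C1CSCSC1 | starting material
2 | 2-lithio-1,3-dithiane | [Li]C1SCCCS1 | intermediate
3 | 2-(tert-butyldimethylsilyl)-1,3-dithiane | CC(C)(C)[Si](C)(C)C1SCCCS1 | intermediate
4 | 2-methylprop-2-en-1-ol | C=C(C)CO | starting material
5 | (S)-2-methylglycidol, [(2S)-2-methyloxiran-2-yl]methanol | C[C@]1(CO)CO1 | intermediate
6 | (2R)-2-{[(4-methoxybenzyl)oxy]methyl}-2-methyloxirane | C[C@]1(COCc2ccc(OC)cc2)CO1 | intermediate
7 | but-2-yn-1-ol | CC#CCO | starting material
8 | sodium 2,2-bis(2-methoxyethoxy)-3-methyl-2,5-dihydro-1,2-oxaaluminol-2-uide (cyclic alkenylalanate) | CC1=CCO[Al-]1(OCCOC)OCCOC.[Na+] | intermediate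
9 | (2Z)-3-iodobut-2-en-1-ol | C/C(I)=C/CO | intermediate
10 | (2Z)-3-iodobut-2-enal | C/C(I)=C/C=O | intermediate
11 | (3S,4Z)-5-iodohexa-1,4-dien-3-ol | C=C[C@@H](/C=C(/C)I)O | intermediate
12 | (3S,4Z)-5-iodohexa-1,4-dien-3-yl prop-2-enoate | C=C[C@@H](/C=C(/C)I)OC(=O)C=C | intermediate
13 | (5S)-5-[(1Z)-2-iodoprop-1-en-1-yl]furan-2(5H)-one | O=C1C=C[C@@H](/C=C(/C)I)O1 | intermediate
14 | 2-lithio-2-(tert-butyldimethylsilyl)-1,3-dithiane | CC(C)(C)[Si](C)(C)C1([Li])SCCCS1 | intermediate
15 | lithium (2R)-1-[2-(tert-butyldimethylsilyl)-1,3-dithian-2-yl]-3-[(4-methoxybenzyl)oxy]-2-methylpropan-2-olate | COc1ccc(COC[C@](C)(O[Li])CC2(SCCCS2)[Si](C)(C)C(C)(C)C)cc1 | intermediate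
16 | 2-lithio-2-[(2R)-2-(tert-butyldimethylsilyloxy)-3-(4-methoxybenzyloxy)-2-methylpropyl]-1,3-dithiane | COc1ccc(COC[C@](C)(O[Si](C)(C)C(C)(C)C)CC2([Li])SCCCS2)cc1 | intermediate
17 | lithium (4S,5S)-4-{2-[(2R)-2-(tert-butyldimethylsilyloxy)-3-(4-methoxybenzyloxy)-2-methylpropyl]-1,3-dithian-2-yl}-5-[(1Z)-2-iodoprop-1-en-1-yl]-4,5-dihydrofuran-2-olate | COc1ccc(COC[C@](C)(O[Si](C)(C)C(C)(C)C)CC2(SCCCS2)[C@H]3C=C(O[Li])O[C@@H]3/C=C(/C)I)cc1 | intermediate
18 | (3S,4S,5S)-4-{2-[(2R)-2-(tert-butyldimethylsilyloxy)-3-(4-methoxybenzyloxy)-2-methylpropyl]-1,3-dithian-2-yl}-5-[(1Z)-2-iodoprop-1-en-1-yl]-3-methyloxolan-2-one | COc1ccc(COC[C@](C)(O[Si](C)(C)C(C)(C)C)CC2(SCCCS2)[C@H]3[C@H](C)C(=O)O[C@@H]3/C=C(/C)I)cc1 | intermediate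
19 | (3S,4S,5S)-4-[(3R)-3-(tert-butyldimethylsilyloxy)-4-(4-methoxybenzyloxy)-3-methylbutanoyl]-5-[(1Z)-2-iodoprop-1-en-1-yl]-3-methyloxolan-2-one | COc1ccc(COC[C@](C)(O[Si](C)(C)C(C)(C)C)CC(=O)[C@H]2[C@H](C)C(=O)O[C@@H]2/C=C(/C)I)cc1 | intermediate
20 | (3S,4R,5S)-4-[(1R,3R)-3-(tert-butyldimethylsilyloxy)-1-hydroxy-4-(4-methoxybenzyloxy)-3-methylbutyl]-5-[(1Z)-2-iodoprop-1-en-1-yl]-3-methyloxolan-2-one | COc1ccc(COC[C@](C)(O[Si](C)(C)C(C)(C)C)C[C@@H](O)[C@H]2[C@H](C)C(=O)O[C@@H]2/C=C(/C)I)cc1 | intermediate
21 | (Z)-2-methylbut-2-enoate (angelate) of 20 at the C8 hydroxyl (6S,7R,8R,10R,11S in target numbering) | COc1ccc(COC[C@](C)(O[Si](C)(C)C(C)(C)C)C[C@@H](OC(=O)/C(C)=C\C)[C@H]2[C@H](C)C(=O)O[C@@H]2/C=C(/C)I)cc1 | intermediate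
22 | as 21 with the iodide replaced by a (trimethylsilyl)ethynyl group, (4Z)-enyne (6R,7R,8R,10R,11S) | COc1ccc(COC[C@](C)(O[Si](C)(C)C(C)(C)C)C[C@@H](OC(=O)/C(C)=C\C)[C@H]2[C@H](C)C(=O)O[C@@H]2/C=C(/C)C#C[Si](C)(C)C)cc1 | intermediate
23 | C1 primary alcohol from 22 (PMB removed; C10–OTBS, C8 angelate, TMS-enyne) | OC[C@](C)(O[Si](C)(C)C(C)(C)C)C[C@@H](OC(=O)/C(C)=C\C)[C@H]1[C@H](C)C(=O)O[C@@H]1/C=C(/C)C#C[Si](C)(C)C | intermediate
24 | 1-iodoalkyne alcohol (as 23 with C2–I in place of C2–SiMe3) | OC[C@](C)(O[Si](C)(C)C(C)(C)C)C[C@@H](OC(=O)/C(C)=C\C)[C@H]1[C@H](C)C(=O)O[C@@H]1/C=C(/C)C#CI | intermediate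
25 | C1 aldehyde of 24 (α-silyloxy aldehyde with 1-iodoalkyne) | O=C[C@](C)(O[Si](C)(C)C(C)(C)C)C[C@@H](OC(=O)/C(C)=C\C)[C@H]1[C@H](C)C(=O)O[C@@H]1/C=C(/C)C#CI | intermediate
26 | ten-membered cyclic propargylic alcohol: C1–OH (both epimers), C2≡C3, (4Z)-alkene, trans-6,12-lactone, C8 angelate, C10–OTBS (6R,7R,8R,10R,11S) | C/C=C(/C)C(=O)O[C@@H]1C[C@@](C)(O[Si](C)(C)C(C)(C)C)C(O)C#C/C(C)=C\[C@H]2OC(=O)[C@@H](C)[C@@H]21 | intermediate
27 | cyclic C1,C10-diol (26 without the silyl group) | C/C=C(/C)C(=O)O[C@@H]1C[C@@](C)(O)C(O)C#C/C(C)=C\[C@H]2OC(=O)[C@@H](C)[C@@H]21 | intermediate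
28 | cyclic C10-hydroxy C1-ynone | C/C=C(/C)C(=O)O[C@@H]1C[C@@](C)(O)C(=O)C#C/C(C)=C\[C@H]2OC(=O)[C@@H](C)[C@@H]21 | intermediate
29 | CNP0278264.1, (4Z,6R,7R,8R,10R,11S)-8-angeloyloxy-1-oxo-3,10-epoxygermacra-2,4-dien-6,12-olide | C/C=C(/C)C(=O)O[C@@H]1C[C@@]2(C)OC(=CC2=O)/C(C)=C\[C@H]2OC(=O)[C@@H](C)[C@@H]21 | target

**Step count**
Total: 19 steps. Longest linear sequence: 16 steps (7 → 29 through steps 4–8, 9 and 10–19).

**Steps most likely to fail**

1. Step 9. The relay may stall: silyl transfer from carbon to the hindered tertiary alkoxide can lag, and the relayed carbanion can remove the acidic γ-proton (C6–H) of the butenolide instead of adding to C7. Fallback, with each event under separate control: 1,3-dithiane 1 is lithiated to 2 (n-BuLi, THF) and opened with epoxide 6 to give the dithianyl tertiary alcohol F1. O-Silylation (TBSOTf, 2,6-lutidine, CH2Cl2) gives the silyl ether F2. Deprotonation of F2 (t-BuLi, THF/HMPA, −78 °C) generates 16 directly, and this is treated with 13 and then MeI as before (through 17), rejoining the route at 18.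

2. Step 17. Intermolecular coupling and protodemetalation of the alkynylchromium species may outrun closure of the strained ten-membered ring. Fallback, closing the ring at C3–C4 instead of C1–C2: angelate 21 is deprotected with DDQ to the primary alcohol F3 and oxidised (Dess–Martin periodinane) to the aldehyde F4. Ethynylmagnesium bromide (THF, −78 °C) gives the ethynyl carbinol F5 as a mixture of C1 epimers. An intramolecular Sonogashira coupling under high dilution (Pd(PPh3)4, CuI, Et3N, THF, slow addition) then joins C3 to C4 and returns to 26.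

3. Step 11. Hydride may be delivered to the wrong face of the C8 carbonyl if the catalyst does not distinguish the α-branched C7 side from the neopentyl-like C9 side, or if the bias of the C7 stereocentre opposes it. Fallback, stereoinversion instead of stereoselective reduction: ketone 19 is reduced to the 8S alcohol F6 (the epimer formed alongside 20, or made deliberately with (R)-Me-CBS). F6 is esterified with angelic acid under Mitsunobu conditions (PPh3, DIAD, toluene, 0 °C → rt) with inversion at C8, so that it converges on 21.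

**Further compounds**
F1 | step 9 | (2R)-1-(1,3-dithian-2-yl)-3-[(4-methoxybenzyl)oxy]-2-methylpropan-2-ol | COc1ccc(COC[C@](C)(O)CC2SCCCS2)cc1
F2 | step 9 | tert-butyldimethylsilyl ether of F1 | COc1ccc(COC[C@](C)(O[Si](C)(C)C(C)(C)C)CC2SCCCS2)cc1
F3 | step 17 | C1 primary alcohol from 21 (PMB removed, alkenyl iodide retained) | OC[C@](C)(O[Si](C)(C)C(C)(C)C)C[C@@H](OC(=O)/C(C)=C\C)[C@H]1[C@H](C)C(=O)O[C@@H]1/C=C(/C)I
F4 | step 17 | C1 aldehyde from F3 | O=C[C@](C)(O[Si](C)(C)C(C)(C)C)C[C@@H](OC(=O)/C(C)=C\C)[C@H]1[C@H](C)C(=O)O[C@@H]1/C=C(/C)I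
F5 | step 17 | C1 ethynyl carbinol from F4 (C1 epimers) | C#CC(O)[C@](C)(O[Si](C)(C)C(C)(C)C)C[C@@H](OC(=O)/C(C)=C\C)[C@H]1[C@H](C)C(=O)O[C@@H]1/C=C(/C)I
F6 | step 11 | C8 epimer of 20, the (8S)-alcohol | COc1ccc(COC[C@](C)(O[Si](C)(C)C(C)(C)C)C[C@H](O)[C@H]2[C@H](C)C(=O)O[C@@H]2/C=C(/C)I)cc1
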